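**Plan**
- Retrosynthetic cuts: first the O-benzyl bond at C3' and the O-methyl bonds at C5 and C8. Then C4a–C5 of ring A, with C5–C8 folded back into a cyclobutenone. Then C8–C8a, which releases dimethyl squarate and a 2-aryl-4-pyranone. Then O1–C2 and C3–C4 of ring C (hetero-Diels–Alder), leading to the ring B aldehyde and back to syringol.
- Enabling feature: C5, C6, C7 and C8 of ring A each carry oxygen and map one to one onto the four squarate carbons. The C4a=C8a bond is the unsubstituted C5=C6 edge of the pyranone (ring C).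
- Forward order: ring B is functionalised (steps 1–4). Ring C is built on its aldehyde and dehydrogenated (steps 5–6). The squarate is attached at pyranone C6 (step 7). Ring A is closed last (step 8), followed by methylation and debenzylation (steps 9–10).
- Stereochemistry: the target has no stereocentre. C2 of the dihydropyranone and the cyclobutenone carbinol arise racemic and both end as sp2 carbons.

Key step: step 8

Remark on the chemistry: ring A locants follow flavone numbering, and "C6 of the pyranone" is the unsubstituted carbon next to the ring oxygen. Compounds 8, 9, 13 and 15 are racemic, and no enantiocontrol is needed.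

**Step 1**
Reactants: 1 2,6-dimethoxyphenol (syringol)
Product: 2 2-(benzyloxy)-1,3-dimethoxybenzene
Conditions: BnBr, K2CO3, DMF, 60 °C
Reagents that add atoms: benzyl bromide, BrCc1ccccc1
Why: Williamson etherification of the phenoxide with a benzylic bromide installs the one oxygen substituent that must later be freed selectively, as an ether that tolerates every later organometallic, oxidative and thermal step.

**Step 2**
Reactants: 2 2-(benzyloxy)-1,3-dimethoxybenzene
Product: 4 3-(benzyloxy)-2,4-dimethoxybenzaldehyde, via aryl iminium salt 3 (not isolated)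
Conditions: POCl3, DMF, 80 °C; then H2O
Reagents that add atoms: N,N-dimethylformamide, CN(C)C=O; water, O
Why: Vilsmeier–Haack formylation of a 1,2,3-trialkoxybenzene goes ortho to one outer methoxy group and para to the other, because the flanked central benzyloxy group is twisted out of conjugation, and the two such positions are equivalent by symmetry.

**Step 3**
Reactants: 4 3-(benzyloxy)-2,4-dimethoxybenzaldehyde
Product: 5 3-(benzyloxy)-5-bromo-2,4-dimethoxybenzaldehyde
Conditions: NBS, MeCN, 25 °C, dark
Reagents that add atoms: N-bromosuccinimide, O=C1CCC(=O)N1Br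
Why: Electrophilic aromatic bromination should take C5, which is ortho to the 4-methoxy group, para to the 2-methoxy group and meta to the formyl group, whereas C6 is deactivated by the adjacent aldehyde.

**Step 4**
Reactants: 5 3-(benzyloxy)-5-bromo-2,4-dimethoxybenzaldehyde
Product: 6 3-(benzyloxy)-2,4,5-trimethoxybenzaldehyde
Conditions: NaOMe, CuBr (10 mol %), MeOH–DMF, 100 °C
Reagents that add atoms: sodium methoxide, [Na+].[O-]C
Why: Ullmann-type copper-catalysed methoxylation of an aryl bromide is compatible with a non-enolisable benzaldehyde, which is reversibly masked as its hemiacetal alkoxide in methanolic methoxide, and it completes the ring B oxygenation pattern.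

**Step 5**
Reactants: 6 3-(benzyloxy)-2,4,5-trimethoxybenzaldehyde; 7 (E)-1-methoxy-3-(trimethylsilyloxy)buta-1,3-diene
Product: 9 2-[3-(benzyloxy)-2,4,5-trimethoxyphenyl]-2,3-dihydro-4H-pyran-4-one (racemic), via silyloxy dihydropyran cycloadduct 8 (not isolated)
Conditions: ZnCl2, THF, 25 °C; then TFA, CH2Cl2, 0 °C
Reagents that add atoms: none
Why: Lewis acid-catalysed hetero-Diels–Alder reaction of the zinc-chelated ortho-methoxy aldehyde with the electron-rich siloxydiene, then acid-induced loss of methanol and the silyl group, should give the dihydropyranone, whose C2 centre is racemic and is removed in step 6.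

**Step 6**
Reactants: 9 2-[3-(benzyloxy)-2,4,5-trimethoxyphenyl]-2,3-dihydro-4H-pyran-4-one
Product: 10 2-[3-(benzyloxy)-2,4,5-trimethoxyphenyl]-4H-pyran-4-one
Conditions: DDQ, 1,4-dioxane, 90 °C
Reagents that add atoms: none
Why: DDQ dehydrogenation of the flavanone-to-flavone kind should work because the C2 hydrogen is benzylic to an ortho,para-dialkoxy arene and alpha to the ring oxygen, so hydride abstraction and loss of a C3 proton give the pyranone.

**Step 7**
Reactants: 10 2-[3-(benzyloxy)-2,4,5-trimethoxyphenyl]-4H-pyran-4-one; 11 dimethyl squarate (3,4-dimethoxycyclobut-3-ene-1,2-dione)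
Product: 13 4-{6-[3-(benzyloxy)-2,4,5-trimethoxyphenyl]-4-oxo-4H-pyran-2-yl}-4-hydroxy-2,3-dimethoxycyclobut-2-en-1-one (racemic), via pyranon-6-ylmagnesium chloride 12 (not isolated)
Conditions: TMPMgCl·LiCl (1.2 equiv), THF, −40 °C; then 11 (1.5 equiv), −78 °C; aq NH4Cl
Reagents that add atoms: none
Why: Deprotonative magnesiation with a hindered, non-nucleophilic amide base should take the CH next to the ring oxygen, the most acidic site as in C2 metalation of chromones, and 1,2-addition of the organomagnesium to one of the two equivalent squarate carbonyls at low temperature gives the carbinol without regiochemical choice.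

**Step 8**
Reactants: 13 4-{6-[3-(benzyloxy)-2,4,5-trimethoxyphenyl]-4-oxo-4H-pyran-2-yl}-4-hydroxy-2,3-dimethoxycyclobut-2-en-1-one
Product: 16 3'-benzyloxy-5,8-dihydroxy-6,7,2',4',5'-pentamethoxyflavone, via dienylketene 14 (not isolated), via 4aH-chromenedione tautomer 15 (not isolated)
Conditions: degassed p-xylene (0.02 M), 138 °C, Ar
Reagents that add atoms: none
Why: Heating should open the cyclobutenone by conrotatory 4π cleavage of the C(=O)–C(OH) bond to dienylketene 14, in which the pyranone C5=C6 bond ends the triene; a thermal 6π electrocyclisation then joins the ketene carbon (future C5) to the pyranone CH (future C4a) to give dienone 15, and enolisation to the aromatic 5,8-hydroquinone 16 drives the sequence. The closest known reaction type is the Moore ring expansion of 4-aryl-, 4-heteroaryl- and 4-alkenyl-4-hydroxycyclobutenones derived from squarates; the 4-oxopyranyl group is a new, electron-poor member of that class, and its weakly aromatic vinylogous-ester double bond is expected to behave like an alkenyl arm. Ring A closes in the 6π-electrocyclic mode as a six-membered carbocycle through the C4a–C5 bond. No stereocentre is formed, and the racemic carbinol carbon becomes the sp2 carbon C8. The step needs torquoselectivity, which the electron-donating hydroxyl provides by rotating outward, so the pyranonyl group turns inward beside the ketene and the hydroxyl is kept away from lactonisation to a furanone. Regiochemistry is fixed because C4a is the only carbon within reach of the ketene, and the two squarate methoxy groups end at C6 and C7 whichever carbonyl was attacked in step 7.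

**Step 9**
Reactants: 16 3'-benzyloxy-5,8-dihydroxy-6,7,2',4',5'-pentamethoxyflavone
Product: 17 2-[3-(benzyloxy)-2,4,5-trimethoxyphenyl]-5,6,7,8-tetramethoxy-4H-chromen-4-one
Conditions: MeI (excess), K2CO3, degassed DMF, 50 °C, Ar
Reagents that add atoms: iodomethane, CI
Why: Williamson O-methylation in warm DMF with excess iodomethane should alkylate both the free 8-hydroxyl and the carbonyl-chelated 5-hydroxyl, while exclusion of air keeps the electron-rich hydroquinone dianion from oxidising to the 5,8-quinone.

**Step 10**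
Reactants: 17 2-[3-(benzyloxy)-2,4,5-trimethoxyphenyl]-5,6,7,8-tetramethoxy-4H-chromen-4-one
Product: 18 agehoustin C
Conditions: H2 (1 atm), Pd/C (10 wt %), EtOAc–MeOH, 25 °C
Reagents that add atoms: none
Why: Catalytic hydrogenolysis cleaves the benzyl aryl ether at ambient pressure, and it should leave the aryl methyl ethers and the conjugated C2=C3 bond of the flavone untouched.

**Compound list**
1 | 2,6-dimethoxyphenol (syringol) | COc1cccc(OC)c1O | starting material
2 | 2-(benzyloxy)-1,3-dimethoxybenzene | COc1cccc(OC)c1OCc1ccccc1 | intermediate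
3 | N-[3-(benzyloxy)-2,4-dimethoxybenzylidene]-N-methylmethanaminium dichlorophosphate (not isolated) | C[N+](C)=Cc1ccc(OC)c(OCc2ccccc2)c1OC.[O-]P(=O)(Cl)Cl | intermediate
4 | 3-(benzyloxy)-2,4-dimethoxybenzaldehyde | O=Cc1ccc(OC)c(OCc2ccccc2)c1OC | intermediate
5 | 3-(benzyloxy)-5-bromo-2,4-dimethoxybenzaldehyde | O=Cc1cc(Br)c(OC)c(OCc2ccccc2)c1OC | intermediate
6 | 3-(benzyloxy)-2,4,5-trimethoxybenzaldehyde | O=Cc1cc(OC)c(OC)c(OCc2ccccc2)c1OC | intermediate
7 | (E)-1-methoxy-3-(trimethylsilyloxy)buta-1,3-diene | CO/C=C/C(=C)O[Si](C)(C)C | starting material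
8 | 2-[3-(benzyloxy)-2,4,5-trimethoxyphenyl]-6-methoxy-4-(trimethylsilyloxy)-3,6-dihydro-2H-pyran (racemic, cis/trans mixture, not isolated) | COC1C=C(O[Si](C)(C)C)CC(c2cc(OC)c(OC)c(OCc3ccccc3)c2OC)O1 | intermediate
9 | 2-[3-(benzyloxy)-2,4,5-trimethoxyphenyl]-2,3-dihydro-4H-pyran-4-one (racemic) | O=C1C=COC(c2cc(OC)c(OC)c(OCc3ccccc3)c2OC)C1 | intermediate
10 | 2-[3-(benzyloxy)-2,4,5-trimethoxyphenyl]-4H-pyran-4-one | COc1cc(-c2cc(=O)cco2)c(OC)c(OCc2ccccc2)c1OC | intermediate
11 | dimethyl squarate (3,4-dimethoxycyclobut-3-ene-1,2-dione) | COC1=C(OC)C(=O)C1=O | starting material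
12 | {6-[3-(benzyloxy)-2,4,5-trimethoxyphenyl]-4-oxo-4H-pyran-2-yl}magnesium chloride (LiCl complex, not isolated) | COc1cc(-c2cc(=O)cc([Mg]Cl)o2)c(OC)c(OCc2ccccc2)c1OC | intermediate
13 | 4-{6-[3-(benzyloxy)-2,4,5-trimethoxyphenyl]-4-oxo-4H-pyran-2-yl}-4-hydroxy-2,3-dimethoxycyclobut-2-en-1-one (racemic) | COC1=C(OC)C(O)(c2cc(=O)cc(-c3cc(OC)c(OC)c(OCc4ccccc4)c3OC)o2)C1=O | intermediate
14 | (3Z)-4-{6-[3-(benzyloxy)-2,4,5-trimethoxyphenyl]-4-oxo-4H-pyran-2-yl}-4-hydroxy-2,3-dimethoxybuta-1,3-dien-1-one (not isolated) | O=C=C(OC)/C(OC)=C(/O)c1cc(=O)cc(-c2cc(OC)c(OC)c(OCc3ccccc3)c2OC)o1 | intermediate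
15 | 2-[3-(benzyloxy)-2,4,5-trimethoxyphenyl]-8-hydroxy-6,7-dimethoxy-4aH-chromene-4,5-dione (racemic, not isolated) | COC1=C(OC)C(=O)C2C(=O)C=C(c3cc(OC)c(OC)c(OCc4ccccc4)c3OC)OC2=C1O | intermediate
16 | 2-[3-(benzyloxy)-2,4,5-trimethoxyphenyl]-5,8-dihydroxy-6,7-dimethoxy-4H-chromen-4-one (3'-benzyloxy-5,8-dihydroxy-6,7,2',4',5'-pentamethoxyflavone) | COc1cc(-c2cc(=O)c3c(O)c(OC)c(OC)c(O)c3o2)c(OC)c(OCc2ccccc2)c1OC | intermediate
17 | 2-[3-(benzyloxy)-2,4,5-trimethoxyphenyl]-5,6,7,8-tetramethoxy-4H-chromen-4-one | COc1cc(-c2cc(=O)c3c(OC)c(OC)c(OC)c(OC)c3o2)c(OC)c(OCc2ccccc2)c1OC | intermediate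
18 | agehoustin C, 2-(3-hydroxy-2,4,5-trimethoxyphenyl)-5,6,7,8-tetramethoxy-4H-chromen-4-one | COc1cc(-c2cc(=O)c3c(OC)c(OC)c(OC)c(OC)c3o2)c(OC)c(O)c1OC | target

**Totals**
Total step count: 10. Longest linear sequence: 10 steps, from 1 to 18. Compounds 7 and 11 are purchased and enter at steps 5 and 7.

**Steps most likely to fail**

Step 7. The base may metalate C3 or C5 beside the carbonyl instead of C6, or the magnesiated pyranone may ring-open before it meets the squarate. The fallback sets out from 10 and separates metalation from addition. Zincation with TMPZnCl·LiCl in the presence of BF3·OEt2 (THF, −40 °C), where the carbonyl-bound Lewis acid keeps the base away from C3 and C5, should give the stable {6-[3-(benzyloxy)-2,4,5-trimethoxyphenyl]-4-oxo-4H-pyran-2-yl}zinc chloride F1. Iodinolysis with I2 then gives 2-[3-(benzyloxy)-2,4,5-trimethoxyphenyl]-6-iodo-4H-pyran-4-one F2, which is isolated so that the site of substitution can be assigned. Iodine–magnesium exchange with iPrMgCl·LiCl at −78 °C, with no amide base present, regenerates 12 at low temperature. Addition to 11 brings the route back at 13.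

Step 8. The hydroxyl may rotate inward during ring opening so that the ketene lactonises to a furanone, or the pyranone arm may degrade thermally before the electrocyclisation. The fallback sets out from 6 and builds rings C and A by classical flavone chemistry. Claisen–Schmidt condensation of 6 with purchased 1-(2-hydroxy-3,4,5,6-tetramethoxyphenyl)ethan-1-one (CC(=O)c1c(O)c(OC)c(OC)c(OC)c1OC; KOH, EtOH, 25 °C) should give (E)-3-[3-(benzyloxy)-2,4,5-trimethoxyphenyl]-1-(2-hydroxy-3,4,5,6-tetramethoxyphenyl)prop-2-en-1-one F3. Oxidative cyclisation of this 2'-hydroxychalcone (I2 cat., DMSO, 120 °C, short reaction time to spare the 5-methoxy group) comes back to the route at 17.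

Step 6. Hydride abstraction may stall, or DDQ may degrade the electron-rich ring B by charge-transfer oxidation. The fallback sets out from 6 and adjusts the oxidation level on the open chain instead of on the ring. Aldol addition of the lithium enolate of (E)-4-methoxybut-3-en-2-one (LiHMDS, THF, −78 °C) to 6 should give (E)-5-[3-(benzyloxy)-2,4,5-trimethoxyphenyl]-5-hydroxy-1-methoxypent-1-en-3-one F4 (racemic). Oxidation of the secondary alcohol with DMP (CH2Cl2, 25 °C) gives (E)-1-[3-(benzyloxy)-2,4,5-trimethoxyphenyl]-5-methoxypent-4-ene-1,3-dione F5. Acid-induced cyclisation with loss of methanol (TFA, CH2Cl2, 25 °C) comes back to the route at 10.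

**Further compounds**
F1 | step 7 | {6-[3-(benzyloxy)-2,4,5-trimethoxyphenyl]-4-oxo-4H-pyran-2-yl}zinc chloride | COc1cc(-c2cc(=O)cc([Zn]Cl)o2)c(OC)c(OCc2ccccc2)c1OC
F2 | step 7 | 2-[3-(benzyloxy)-2,4,5-trimethoxyphenyl]-6-iodo-4H-pyran-4-one | COc1cc(-c2cc(=O)cc(I)o2)c(OC)c(OCc2ccccc2)c1OC
F3 | step 8 | (E)-3-[3-(benzyloxy)-2,4,5-trimethoxyphenyl]-1-(2-hydroxy-3,4,5,6-tetramethoxyphenyl)prop-2-en-1-one | COc1cc(/C=C/C(=O)c2c(O)c(OC)c(OC)c(OC)c2OC)c(OC)c(OCc2ccccc2)c1OC
F4 | step 6 | (E)-5-[3-(benzyloxy)-2,4,5-trimethoxyphenyl]-5-hydroxy-1-methoxypent-1-en-3-one (racemic) | CO/C=C/C(=O)CC(O)c1cc(OC)c(OC)c(OCc2ccccc2)c1OC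
F5 | step 6 | (E)-1-[3-(benzyloxy)-2,4,5-trimethoxyphenyl]-5-methoxypent-4-ene-1,3-dione | CO/C=C/C(=O)CC(=O)c1cc(OC)c(OC)c(OCc2ccccc2)c1OC
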